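**Assumption:** the target SMILES has no stereocentre and no configurationally stable axis, so the compound is achiral and "single enantiomer" does not apply. The one transient stereocentre (in 11) is formed racemic and is destroyed on aromatisation.

## Retrosynthetic overview
1. Target 13 comes from bis-TBS ether 12 by global desilylation. Ring A is purchased as methyl 2,4,6-trihydroxybenzoate.
2. The hexasubstituted ring B is the only ring formed. It is built last from cyclobutenone 11 by a Moore–Liebeskind 4π-opening/6π-closure, which fixes which oxygen is OH and which is OMe.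
3. Cyclobutenone 11 comes from regioselective 1,2-addition of 1,2-diprenylvinyllithium to the mixed aryl methyl squarate 6, with a MeOTf trap of the alkoxide. The vinyllithium derives from the symmetric alkyne 9.
4. The "diaryl ether" C–O bond is made on the squarate, by vinylogous acyl substitution of chlorosquarate 5 with phenol 2. No Ullmann, SNAr or quinone coupling is used.

## Route

**Step 1**
Reactants: 1, methyl 2,4,6-trihydroxybenzoate
Product: 2, methyl 2,4-bis(tert-butyldimethylsilyloxy)-6-hydroxybenzoate
Conditions: TBSCl (2.05 equiv), imidazole, CH2Cl2/DMF, 0 °C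
Reagents that add atoms: TBSCl, CC(C)(C)[Si](C)(C)Cl
Why: Selective silylation works because the 4-OH and one of the two equivalent ortho-OH groups react, while the last OH is strongly hydrogen-bonded to the ester C=O and is much slower.

**Step 2**
Reactants: 3, squaric acid
Product: 4, 3,4-dichlorocyclobut-3-ene-1,2-dione (squaryl dichloride)
Conditions: (COCl)2 (2.2 equiv), cat. DMF, 1,2-DCE, 50 °C
Reagents that add atoms: oxalyl chloride, O=C(Cl)C(=O)Cl
Why: This is a Vilsmeier-type chlorination of a vinylogous diacid, the standard preparation of squaryl dichloride.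

**Step 3**
Reactants: 4
Product: 5, 3-chloro-4-methoxycyclobut-3-ene-1,2-dione
Conditions: MeOH (1.0 equiv), Et2O, 0 °C → rt, N2 sweep
Reagents that add atoms: methanol, CO
Why: This is a vinylogous acyl substitution (addition–elimination), and the first OMe donor deactivates the remaining C–Cl, so mono-esterification can be stopped cleanly.

**Step 4**
Reactants: 2 and 5
Product: 6, methyl 2,4-bis(TBSO)-6-[(2-methoxy-3,4-dioxocyclobut-1-en-1-yl)oxy]benzoate (mixed aryl methyl squarate)
Conditions: 2, NaH, THF, 0 °C; then add to 5, THF, −78 → −20 °C; rapid filtration through neutral silica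
Reagents that add atoms: none (both partners are listed reactants)
Why: O-acylation-type addition–elimination of the phenoxide on the vinylogous acid chloride displaces chloride rather than methoxide, so the hindered aryl C–O bond forms at a highly electrophilic sp2 carbon.

**Step 5**
Reactants: 7, acetylene; 8, prenyl bromide (2.1 equiv)
Product: 9, 2,9-dimethyldeca-2,8-dien-5-yne (diprenylacetylene)
Conditions: 7, EtMgBr (2 equiv), Et2O–THF, reflux; then CuCl (10 mol %), 8, 50 °C
Reagents that add atoms: prenyl bromide (8), CC(C)=CCBr
Why: Cu(I)-catalysed allylation of the acetylene bis-Grignard (Iotsich reagent) gives the skipped enyne, with copper acetylides attacking prenyl halides mainly at the primary (SN2) terminus.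

**Step 6**
Reactants: 9
Product: 10, (5E)-5-iodo-2,9-dimethyldeca-2,5,8-triene
Conditions: Cp2Zr(H)Cl (1.2 equiv), THF, rt, dark; then I2, −78 → 0 °C
Reagents that add atoms: iodine, II
Why: Schwartz hydrozirconation/iodinolysis is selective for the alkyne over trisubstituted alkenes, the symmetric alkyne removes any regiochemical issue, and syn addition gives the E-iodide with H cis to iodine.

**Step 7 (key step, part 1)**
Reactants: 10 and 6
Product: 11, (±)-methyl 2,4-bis(TBSO)-6-({3-[(5E)-2,9-dimethyldeca-2,5,8-trien-5-yl]-2,3-dimethoxy-4-oxocyclobut-1-en-1-yl}oxy)benzoate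
Conditions: 10 (1.15 equiv), t-BuLi (2.3 equiv), Et2O, −78 °C; cannulate into 6, THF, −78 °C; then MeOTf (3 equiv), −78 → 0 °C
Reagents that add atoms: methyl triflate, COS(=O)(=O)C(F)(F)F
Why: Proposed new method: the closest known reaction type is the Moore/Liebeskind regioselective 1,2-addition of organolithiums to unsymmetrical cyclobutenediones with in situ MeOTf capture of the alkoxide, extended here to an aryl/alkyl squarate, where the C=O next to C–OMe is conjugated only to the weakly donating, ester-bearing aryloxy group and is also the less hindered carbonyl, so electronics and sterics both direct attack there, the hindered 2,6-disubstituted benzoate is untouched at −78 °C, and the new quaternary stereocentre is racemic and erased in step 8.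

**Step 8 (key step, part 2)**
Reactants: 11
Product: 12, methyl 2,4-bis(TBSO)-6-[2-hydroxy-5,6-dimethoxy-3,4-bis(3-methylbut-2-enyl)phenoxy]benzoate
Conditions: degassed PhMe (0.02 M), 110 °C, Ar
Reagents that add atoms: none
Why: In this Moore–Liebeskind ring expansion, 4π-opening turns the 4-OMe outward and the alkenyl inward, 6π-closure of the dienylketene (H on the inside of the E-terminus) and tautomerisation build ring B, and the ketene carbon becomes the free OH next to OAr while the pre-methylated oxygen becomes the 5′-OMe.

**Step 9**
Reactants: 12
Product: 13, 4-methylhydroatrovirinone, i.e. methyl 2,4-dihydroxy-6-[2-hydroxy-5,6-dimethoxy-3,4-bis(3-methylbut-2-enyl)phenoxy]benzoate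
Conditions: Et3N·3HF, THF, 0 °C → rt, Ar
Reagents that add atoms: none
Why: Fluoride desilylation of the aryl silyl ethers under near-neutral conditions avoids acid-induced chroman formation from the ortho-prenylphenol and base-induced lactonisation to the depsidone.

## Compound list
| No. | Name | SMILES | Role |
|---|---|---|---|
| 1 | methyl 2,4,6-trihydroxybenzoate | COC(=O)c1c(O)cc(O)cc1O | starting material |
| 2 | methyl 2,4-bis(TBSO)-6-hydroxybenzoate | COC(=O)c1c(O)cc(O[Si](C)(C)C(C)(C)C)cc1O[Si](C)(C)C(C)(C)C | intermediate |
| 3 | squaric acid | OC1=C(O)C(=O)C1=O | starting material |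
| 4 | squaryl dichloride | ClC1=C(Cl)C(=O)C1=O | intermediate |
| 5 | 3-chloro-4-methoxycyclobut-3-ene-1,2-dione | COC1=C(Cl)C(=O)C1=O | intermediate |
| 6 | mixed aryl methyl squarate | COC(=O)c1c(OC2=C(OC)C(=O)C2=O)cc(O[Si](C)(C)C(C)(C)C)cc1O[Si](C)(C)C(C)(C)C | intermediate |
| 7 | acetylene | C#C | starting material |
| 8 | prenyl bromide | CC(C)=CCBr | starting material |
| 9 | 2,9-dimethyldeca-2,8-dien-5-yne | CC(C)=CCC#CCC=C(C)C | intermediate |
| 10 | (5E)-5-iodo-2,9-dimethyldeca-2,5,8-triene | CC(C)=CC/C(I)=C\CC=C(C)C | intermediate |
| 11 | (±)-2-aryloxy-3,4-dimethoxy-4-alkenylcyclobutenone | COC(=O)c1c(OC2=C(OC)C(OC)(/C(CC=C(C)C)=C/CC=C(C)C)C2=O)cc(O[Si](C)(C)C(C)(C)C)cc1O[Si](C)(C)C(C)(C)C | intermediate |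
| 12 | bis-TBS 4-methylhydroatrovirinone | COC(=O)c1c(Oc2c(O)c(CC=C(C)C)c(CC=C(C)C)c(OC)c2OC)cc(O[Si](C)(C)C(C)(C)C)cc1O[Si](C)(C)C(C)(C)C | intermediate |
| 13 | 4-methylhydroatrovirinone (achiral) | COC(=O)c1c(O)cc(O)cc1Oc1c(O)c(CC=C(C)C)c(CC=C(C)C)c(OC)c1OC | target |

## Summary
**Total steps:** 9.
**Longest linear sequence:** 6 steps (3 → 4 → 5 → 6 → 11 → 12 → 13).

**Three steps most likely to fail, each with one fallback**

1. **Step 7: wrong carbonyl attacked.**
   - Swap the roles of the two oxygens. The adduct from attack next to C–OAr is trapped as a silyl ether (TBSOTf) instead of a methyl ether.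
   - It is then ring-expanded, the ketene-derived phenol is methylated (MeI/K2CO3), and step 9 removes all the silyl groups.
   - Both regioisomeric adducts therefore converge on 13.

2. **Step 4: aryl squarate 6 too labile to make or handle, or it expels aryloxide in step 7.**
   - Abandon the aryl squarate and add lithiated 10 to commercial dimethyl squarate.
   - Thermolysis and oxidation give 2,3-dimethoxy-5,6-diprenyl-1,4-benzoquinone.
   - Attach phenoxide 2 by addition–elimination at either of the two equivalent OMe positions, giving protected atrovirinone, then reduce with Na2S2O4.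
   - Mask the OH ortho to OAr by lactonisation onto the ring-A ester (depsidone), methylate the remaining OH, reopen with NaOMe/MeOH, and desilylate.

3. **Step 5: SN2/SN2′ mixtures or mono/bis-alkylation mixtures.**
   - Change the bond-forming logic to a Pd π-allyl (Stille) coupling of commercial bis(tributylstannyl)acetylene with prenyl bromide or acetate, which couples at the less substituted allyl terminus.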